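## Analysis of the target

The target is a diaryl ether of two hexasubstituted benzene rings and has no stereocenter. Ring A (C1 to C6) is methyl β-orcinolcarboxylate with one more oxygen: C1 CO2Me, C2 Me, C3 O-aryl, C4 OH, C5 Me, C6 OH. Ring B (C1' to C6') is a chlorinated, formylated orsellinic acid bound through its C1' oxygen: C2' CHO, C3' OH, C4' Cl, C5' Me, C6' CO2H. Stereochemistry appears only in passing, as the enol ether geometry of one intermediate and two sp3 carbons of a later one, and all of it is erased. The sensitive groups are the aldehyde ortho to a phenol, the aryl chloride (no hydrogenolysis), the electron-rich phenols, and two carboxyl groups that must end in different states (methyl ester on ring A, free acid on ring B). The hard part is the ether: C3 lies between C2–Me and C4–OH and C1' between C2'–CHO and C6'–CO2H, so joining two finished arenes would mean forcing a tetra-ortho-substituted C–O bond. In addition every ring carbon is substituted, so each group must be placed without regiochemical choice. The plan rests on ring B being an orsellinate: C6' with its carboxyl, C1' and C2' form an acetoacetate unit, and C3', C4', C5' with its methyl form a crotonate unit. With the C1' oxygen already arylated, ring B one oxidation level down is the aryl enol ether of a cyclohexane-1,3-dione ester, so the ether bond can be made on an open-chain carbon before ring B exists.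

## Retrosynthetic reasoning

**Protecting groups (16 from 15 from 14).** The last two operations cut only oxygen–protecting-group bonds: the benzyl ethers on the C4 and C6 oxygens (16 from 15) and the tert-butyl ester on the C6' carboxyl (15 from 14). Benzyl is chosen because it has to survive a strong base, a quinone oxidant, an electrophilic chlorination and a basic formylation, and can be removed by a Lewis acid without hydrogen. tert-Butyl is chosen because ring B's ester must fall while ring A's methyl ester stays, and because it is inert as an acyl acceptor in the annulation.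

**C2'–CHO (14 from 13).** The formyl carbon is cut off last among the ring substituents. In 13 the carbon C2' is the only open position and is ortho to the free C3'–OH, so a phenol-directed ortho-formylation has no choice of site. The forward reaction must spare the tert-butyl ester, which rules out a strongly Lewis-acidic formylation.

**C4'–Cl (13 from 12).** In 12 two positions are open. C4' is ortho to the C3'–OH and para to the ether oxygen, the site electrophiles prefer in resorcinol monoethers. C2' lies between two oxygens, next to the bulky aryloxy group. The halogen is therefore introduced first and should take C4'; in the reverse order the formyl group would go to C4'.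

**Aromatization (12 from 11).** No skeletal bond is cut. Ring B is taken down one oxidation level to the 3-aryloxycyclohexenone 11. This turns an arene problem into a carbonyl-condensation problem; the forward step only has to remove two hydrogens from a ring that is already doubly activated for enolization.

**C5'–C6' and C2'–C3' (11 from 8 and 9).** These two cuts divide ring B into two four-carbon pieces along its acetate pattern and leave the ether oxygen on an acyclic enol ether carbon. All of ring B then comes from 9 and a butenoate, and the hindered C1'–O bond never has to be formed on an arene. In the forward direction the dienolate of 8 must bond through its α-carbon C6' to C5' of 9 and then through its γ-carbon C2' to the ester carbonyl C3'.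

**C1'–O (8 from 5 and 7; 7 from 6).** The enol ether is cut at the oxygen–C1' bond, which corresponds to conjugate addition of the phenol 5 to the alkynoate 7. The sp carbon carries no flanking substituents, so the di-ortho-substituted phenol can reach it. The ester 7 comes from the acid 6 by tert-butylation.

**C3–O (5 from 3 via 4, 3 from 2, 2 from 1).** The C3 oxygen is traced back to a formyl group, a latent hydroxyl through peracid rearrangement, and the formyl group to the C3–H of 1, the only unsubstituted carbon of that ring. Benzylation is placed between the two operations. The formylation then profits from the free phenols, and the peracid meets an aldehyde with ether oxygens ortho and para, which favours aryl migration.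

## Alternatives that were turned down

**Alternative 1:** Ring B is cut at C1'–C6' and C4'–C5', and the C6' carboxyl is read as the lactone of a depsidone closed onto the C4 oxygen.
- Forward key step: the precursor A2 carries a 3-chloro-4-methoxy-2-pyranon-6-yl group on the C3 oxygen and a but-2-ynoyl ester on the C4 oxygen. On heating, the alkyne adds across the pyranone and decarboxylative cycloreversion gives the depsidone A1.
- For it: the tether fixes the orientation of the alkyne, chlorine and the C3' oxygen arrive with the pyranone, and the arene forms at the right oxidation level. On these three points it is stronger than the chosen route, which needs a dehydrogenation and a late chlorination.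
- Against it: A2 requires three differentiated oxygens on ring A. The hindered C3 oxygen must still be attached to a substituted sp2 carbon, now C6 of a pyranone, which is a poorer acceptor than an alkynoate. The cycloaddition passes through a bridged bicycle whose tether ends as a seven-membered ring, so it needs temperatures at which an aryl alkynoate can transacylate. After A1, lactone opening selective over the methyl ester, formylation and O-demethylation remain.
- Comparison: the chosen strategy is shorter and starts from commercial 1, in which ring A is already complete.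

**Alternative 2:** Ring A is cut at C2–C3 and C4–C5 and ring B is made beforehand.
- Forward key step: the aryloxyketene bis(trimethylsilyl) acetal A4 adds to the pyranone ester A5 in an inverse-demand [4+2] reaction. Decarboxylation and loss of one silyloxy group give A3.
- For it: the ether oxygen is carried in on a two-carbon unit made by simple O-alkylation of a ring B phenol, the C4 and C6 oxygens come out differentiated, and ring B is chlorinated as a small phenol before coupling. That is as good as or better than the chosen route on ether formation and on chlorine.
- Against it: it builds from scratch a ring that can be bought complete. A5 has two methyl-bearing diene termini and a donor methoxy group that lowers its electron demand, so the cycloaddition of the bulky A4 should be slow, with orientation resting on polarization alone. Ring B still has to be made and chlorinated with the same regiochemical question. A3 then needs formylation and two O-demethylations.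
- Comparison: the chosen route builds only ring B, from two four-carbon esters, and has fewer steps.

**Alternative 3:** Ring A is cut at C5–C6, C3–C4 and C1–C6.
- Forward key step: an amine base converts the acid chloride A7 into an aryloxy(vinyl)ketene. This adds to the siloxyalkyne A8 by [2+2]; four-electron ring opening, six-electron ring closure and tautomerization give A6.
- For it: ketene and ynol ether polarity dictate the orientation completely, all six substituents of ring A are set in one mild operation, and C4 and C6 oxygens are differentiated. In regiochemical certainty it is stronger than the chosen key step.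
- Against it: A7 needs the hindered ring B phenol alkylated at a secondary allylic carbon next to a carboxyl, and then an acid chloride made beside a tert-butyl ester. The ketene can dimerize, A8 is sensitive, and ring B with its chlorine must again be prepared first. Formylation and demethylation follow.
- Comparison: like alternative 2 it rebuilds the commercially available ring. The chosen strategy accepts one regiochemical risk in exchange for a short route from 1.

Key step: step 6

Remark on the chemistry: ArO stands for the aryloxy group of phenol 5, that is ring A bonded through C3 with benzyl ethers on the C4 and C6 oxygens (Ar = 2,4-bis(benzyloxy)-5-(methoxycarbonyl)-3,6-dimethylphenyl). Compound 11 is drawn as the ketone-conjugated enol ether; a double-bond isomer formed beside it would give the same phenol 12 in step 7.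

## Route

Step 1
Reactants: 1 methyl 2,4-dihydroxy-3,6-dimethylbenzoate
Product: 2 methyl 5-formyl-2,4-dihydroxy-3,6-dimethylbenzoate (formyl on ring A C3)
Conditions: Cl2CHOMe, TiCl4, CH2Cl2, 0 °C → rt; aq. HCl
Reagents that add atoms: dichloromethyl methyl ether, COC(Cl)Cl; water, O
Why: Rieche formylation; C3 is the only unsubstituted ring carbon, ortho to the C4 phenol and para to the C6 phenol, so the titanium phenoxide should direct the electrophile there without a regiochemical alternative.

Step 2
Reactants: 2 methyl 5-formyl-2,4-dihydroxy-3,6-dimethylbenzoate
Product: 3 methyl 2,4-bis(benzyloxy)-5-formyl-3,6-dimethylbenzoate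
Conditions: BnBr, K2CO3, DMF, 60 °C
Reagents that add atoms: benzyl bromide, BrCc1ccccc1
Why: Williamson ether synthesis; both phenols are hydrogen-bonded to a carbonyl group, so a polar solvent and warming are used, and nothing else in 2 is alkylated.

Step 3
Reactants: 3 methyl 2,4-bis(benzyloxy)-5-formyl-3,6-dimethylbenzoate
Product: 5 methyl 2,4-bis(benzyloxy)-5-hydroxy-3,6-dimethylbenzoate, via aryl formate 4 (not isolated)
Conditions: mCPBA, CH2Cl2, rt; then K2CO3, MeOH, rt
Reagents that add atoms: 3-chloroperoxybenzoic acid, OOC(=O)c1cccc(Cl)c1
Why: Baeyer–Villiger (Dakin-type) oxidation; the aldehyde has benzyloxy groups ortho and para, so the electron-rich aryl group should migrate to oxygen to give formate 4, which mild methanolysis cleaves without touching the hindered methyl ester.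

Step 4
Reactants: 6 but-2-ynoic acid
Product: 7 tert-butyl but-2-ynoate
Conditions: Cl3CC(=NH)OtBu, CH2Cl2–cyclohexane, rt
Reagents that add atoms: tert-butyl 2,2,2-trichloroacetimidate, CC(C)(C)OC(=N)C(Cl)(Cl)Cl
Why: Esterification with a trichloroacetimidate; the acid protonates the imidate and captures the tert-butyl cation, which avoids strong mineral acid and any nucleophile that could add to the alkyne.

Step 5
Reactants: 5 methyl 2,4-bis(benzyloxy)-5-hydroxy-3,6-dimethylbenzoate; 7 tert-butyl but-2-ynoate
Product: 8 tert-butyl (2E)-3-(ArO)but-2-enoate
Conditions: DABCO (0.3 equiv), MeCN, rt → 50 °C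
Reagents that add atoms: none
Why: Amine-catalysed oxa-Michael addition of a phenol to an alkynoate; the amine adds to the ynoate, the resulting zwitterion deprotonates the phenol and the phenoxide enters at the β-carbon, which as an sp carbon tolerates the two ortho substituents; the E isomer, with the methyl group syn to the ester, is the expected and the more stable product.

Step 6
Reactants: 8 tert-butyl (2E)-3-(ArO)but-2-enoate; 9 methyl (2E)-but-2-enoate
Product: 11 tert-butyl 2-(ArO)-6-methyl-4-oxocyclohex-2-ene-1-carboxylate (racemic cis/trans mixture), via open-chain Michael adduct 10 (not isolated)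
Conditions: LiN(SiMe3)2 (1.05 equiv), THF, −78 °C; 9, −78 °C; LiN(SiMe3)2 (1.0 equiv), −78 → 0 °C; AcOH
Reagents that add atoms: none
Why: Proposed new method: a [3+3] Michael–Claisen annulation in which the three-carbon dinucleophile is the lithium dienolate of a β-aryloxycrotonate instead of the usual β-keto ester anion; the closest known reactions are the acetoacetate–crotonate synthesis of dihydro-orsellinates and the kinetic α-selective 1,4-additions of lithium ester dienolates to enoates. LiN(SiMe3)2 removes a proton from the C2' methyl group of 8, which in the E isomer lies syn to the ester carbonyl, and gives the extended dienolate; this amide is chosen because it is too weak to metalate the C2 methyl group of ring A ortho to its ester and too hindered to attack an ester or displace the aryloxy group. The α-carbon C6' adds to C5' of 9 through a lithium-bridged transition state at −78 °C (bond C5'–C6') and gives the ester enolate of 10. Proton transfer from the doubly activated C6'–H to C4' regenerates a dienolate, whose γ-carbon C2' attacks the methyl ester carbonyl C3' (bond C2'–C3'); this 6-exo-trig acyl substitution closes ring B and expels methoxide. The second portion of base, added only after 9 has been consumed, converts the acidic product into its enolate, which makes the closure irreversible and keeps the product from quenching unreacted dienolate. The selectivity needed is α- over γ-attack in the Michael step: the lithium counterion in THF without polar additives at low temperature favours it, and the twisted aryloxy group is only a weak donor towards C2'. The tert-butyl ester is not an acyl acceptor, so only the methyl ester can be attacked in the closure. The two new sp3 centres C5' and C6' form without control as a cis/trans mixture and both become sp2 in step 7.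

Step 7
Reactants: 11 tert-butyl 2-(ArO)-6-methyl-4-oxocyclohex-2-ene-1-carboxylate
Product: 12 tert-butyl 2-(ArO)-4-hydroxy-6-methylbenzoate
Conditions: DDQ (1.2 equiv), 1,4-dioxane, 60 °C
Reagents that add atoms: none
Why: Quinone dehydrogenation of a cyclohexenone to a phenol; the C6'–H is activated by the ester and the vinylogous ketone, so the extended dienol forms readily, hydride is abstracted from C5', and the dienone tautomerizes to the arene, erasing both sp3 centres.

Step 8
Reactants: 12 tert-butyl 2-(ArO)-4-hydroxy-6-methylbenzoate
Product: 13 tert-butyl 6-(ArO)-3-chloro-4-hydroxy-2-methylbenzoate (chlorine on C4')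
Conditions: SO2Cl2 (1.05 equiv), Et2O–CH2Cl2, 0 °C
Reagents that add atoms: sulfuryl chloride, O=S(=O)(Cl)Cl
Why: Electrophilic aromatic chlorination of a phenol; C4' is ortho to the hydroxyl and para to the ether oxygen, the preferred site in resorcinol monoethers, whereas C2' lies between two oxygens beside the bulky aryloxy group; ring A has no free position.

Step 9
Reactants: 13 tert-butyl 6-(ArO)-3-chloro-4-hydroxy-2-methylbenzoate
Product: 14 tert-butyl 6-(ArO)-3-chloro-5-formyl-4-hydroxy-2-methylbenzoate (formyl on C2')
Conditions: MgCl2, Et3N, (CH2O)n, MeCN, 80 °C
Reagents that add atoms: paraformaldehyde (as formaldehyde), C=O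
Why: Magnesium-mediated ortho-formylation of a phenol (Casnati–Skattebøl); the magnesium phenoxide delivers formaldehyde to the only free ortho carbon C2' and a second formaldehyde oxidizes the benzylic alkoxide, under basic conditions that spare the tert-butyl ester and the benzyl ethers, which a TiCl4-based formylation would not.

Step 10
Reactants: 14 tert-butyl 6-(ArO)-3-chloro-5-formyl-4-hydroxy-2-methylbenzoate
Product: 15 6-(ArO)-3-chloro-5-formyl-4-hydroxy-2-methylbenzoic acid
Conditions: TFA, CH2Cl2, 0 °C → rt
Reagents that add atoms: none
Why: Acidolysis of a tert-butyl ester by loss of the tert-butyl cation; the methyl ester, the aldehyde and the aryl benzyl ethers are stable to TFA at room temperature, and both arenes are fully substituted, so the cation cannot alkylate them.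

Step 11
Reactants: 15 6-(ArO)-3-chloro-5-formyl-4-hydroxy-2-methylbenzoic acid
Product: 16 3-chloro-6-[2,4-dihydroxy-5-(methoxycarbonyl)-3,6-dimethylphenoxy]-5-formyl-4-hydroxy-2-methylbenzoic acid (CNP0210944.0)
Conditions: BCl3, C6HMe5, CH2Cl2, −78 → 0 °C; aq. work-up
Reagents that add atoms: none
Why: Lewis-acid debenzylation of aryl benzyl ethers with pentamethylbenzene as a non-basic scavenger for the benzyl cation; the method needs no hydrogen, so the aryl chloride and the aldehyde are kept, and at low temperature the methyl ester is not cleaved.

## Compound list

1 | methyl 2,4-dihydroxy-3,6-dimethylbenzoate | COC(=O)c1c(C)cc(O)c(C)c1O | starting material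
2 | methyl 5-formyl-2,4-dihydroxy-3,6-dimethylbenzoate | COC(=O)c1c(C)c(C=O)c(O)c(C)c1O | intermediate
3 | methyl 2,4-bis(benzyloxy)-5-formyl-3,6-dimethylbenzoate | COC(=O)c1c(C)c(C=O)c(OCc2ccccc2)c(C)c1OCc1ccccc1 | intermediate
4 | methyl 2,4-bis(benzyloxy)-5-(formyloxy)-3,6-dimethylbenzoate (not isolated) | COC(=O)c1c(C)c(OC=O)c(OCc2ccccc2)c(C)c1OCc1ccccc1 | intermediate
5 | methyl 2,4-bis(benzyloxy)-5-hydroxy-3,6-dimethylbenzoate (ArOH) | COC(=O)c1c(C)c(O)c(OCc2ccccc2)c(C)c1OCc1ccccc1 | intermediate
6 | but-2-ynoic acid | CC#CC(=O)O | starting material
7 | tert-butyl but-2-ynoate | CC#CC(=O)OC(C)(C)C | intermediate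
8 | tert-butyl (2E)-3-(ArO)but-2-enoate | COC(=O)c1c(C)c(O/C(C)=C/C(=O)OC(C)(C)C)c(OCc2ccccc2)c(C)c1OCc1ccccc1 | intermediate
9 | methyl (2E)-but-2-enoate | C/C=C/C(=O)OC | starting material
10 | 1-tert-butyl 5-methyl 2-[1-(ArO)ethenyl]-3-methylpentanedioate (diastereomer mixture, racemic; present as its lithium enolate, not isolated) | COC(=O)CC(C)C(C(=O)OC(C)(C)C)C(=C)Oc1c(C)c(C(=O)OC)c(OCc2ccccc2)c(C)c1OCc1ccccc1 | intermediate
11 | tert-butyl 2-(ArO)-6-methyl-4-oxocyclohex-2-ene-1-carboxylate (cis/trans mixture, racemic) | CC1CC(=O)C=C(Oc2c(C)c(C(=O)OC)c(OCc3ccccc3)c(C)c2OCc2ccccc2)C1C(=O)OC(C)(C)C | intermediate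
12 | tert-butyl 2-(ArO)-4-hydroxy-6-methylbenzoate | Cc1cc(O)cc(Oc2c(C)c(C(=O)OC)c(OCc3ccccc3)c(C)c2OCc2ccccc2)c1C(=O)OC(C)(C)C | intermediate
13 | tert-butyl 6-(ArO)-3-chloro-4-hydroxy-2-methylbenzoate | Cc1c(Cl)c(O)cc(Oc2c(C)c(C(=O)OC)c(OCc3ccccc3)c(C)c2OCc2ccccc2)c1C(=O)OC(C)(C)C | intermediate
14 | tert-butyl 6-(ArO)-3-chloro-5-formyl-4-hydroxy-2-methylbenzoate | Cc1c(Cl)c(O)c(C=O)c(Oc2c(C)c(C(=O)OC)c(OCc3ccccc3)c(C)c2OCc2ccccc2)c1C(=O)OC(C)(C)C | intermediate
15 | 6-(ArO)-3-chloro-5-formyl-4-hydroxy-2-methylbenzoic acid | Cc1c(Cl)c(O)c(C=O)c(Oc2c(C)c(C(=O)OC)c(OCc3ccccc3)c(C)c2OCc2ccccc2)c1C(=O)O | intermediate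
16 | 3-chloro-6-[2,4-dihydroxy-5-(methoxycarbonyl)-3,6-dimethylphenoxy]-5-formyl-4-hydroxy-2-methylbenzoic acid | COC(=O)c1c(C)c(Oc2c(C=O)c(O)c(Cl)c(C)c2C(=O)O)c(O)c(C)c1O | target

## Step count and least certain steps

Total step count: 11. Longest linear sequence: 10 steps (steps 1, 2, 3, 5, 6, 7, 8, 9, 10, 11); step 4 is a one-step side branch.

**Step 6 (key step, proposed new method).**
- What may go wrong: the Michael addition may proceed through the γ-carbon C2' instead of the α-carbon C6'. The aryloxy group raises the electron density at C2', and C6' is the more hindered site. This would turn the crotonate unit around in the ring and place the ester between the two oxygens. Reversal of the Michael addition on warming, before the ring closes, would act in the same direction.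
- Fallback, by known reactions, from 5 to 12: phenol 5 displaces fluoride from 4-bromo-2-fluoro-6-methylbenzaldehyde F1 (K2CO3, DMF, 90 °C) to give the diaryl ether aldehyde 2-(ArO)-4-bromo-6-methylbenzaldehyde F2. Chlorite oxidation (NaClO2, NaH2PO4, 2-methylbut-2-ene) gives 2-(ArO)-4-bromo-6-methylbenzoic acid F3. Esterification as in step 4 gives tert-butyl 2-(ArO)-4-bromo-6-methylbenzoate F4. Miyaura borylation (bis(pinacolato)diboron, Pd(dppf)Cl2, KOAc, dioxane) gives the pinacol boronate F5, and oxidation with NaBO3 in aqueous THF gives 12. This route is longer and returns to an arene–arene ether formation, here eased by the ortho aldehyde.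

**Step 5.**
- What may go wrong: slow addition, because the phenol has two ortho substituents and the alkyne carries a β-methyl group, with amine-induced isomerization and oligomerization of the ynoate taking over.
- Fallback from 5 to 8: (2E)-3-chlorobut-2-enoic acid F6 is tert-butylated as in step 4 to tert-butyl (2E)-3-chlorobut-2-enoate F7. The caesium phenoxide of 5 (Cs2CO3, DMF, 60 °C) then replaces chloride by addition–elimination with retention and gives 8.

**Step 7.**
- What may go wrong: hydride abstraction elsewhere, at the benzylic positions of the electron-rich ring A or at the benzyl ethers, or incomplete dehydrogenation if enolization toward C6' is slow.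
- Fallback from 11 to 12: silylation of 11 with tert-butyldimethylsilyl triflate and Et3N gives the extended silyl dienol ether tert-butyl 2-(ArO)-4-[(tert-butyldimethylsilyl)oxy]-6-methylcyclohexa-1,3-diene-1-carboxylate F8. Saegusa–Ito oxidation of F8 with Pd(OAc)2 in MeCN gives the dienone, which tautomerizes to 12.

**Step 8.**
- What may go wrong: chlorination at C2' as well as, or instead of, C4'. Loss of the tert-butyl ester through the hydrogen chloride formed is a second risk.
- Fallback from 12 to 13: bromination with N-bromosuccinimide in MeCN at −20 °C uses a larger and more selective electrophile and should give tert-butyl 6-(ArO)-3-bromo-4-hydroxy-2-methylbenzoate F9. Halogen exchange with excess CuCl in DMF at 130 °C converts F9 into 13.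

**Step 9.**
- What may go wrong: slow attack at C2', which lies between two oxygens on a phenoxide weakened by the chlorine and the para ester, with methoxymethylation of the phenol competing on long heating.
- Fallback from 13 to 14: condensation of 13 with phenylboronic acid and paraformaldehyde (catalytic propanoic acid, toluene, reflux) delivers the carbon intramolecularly and gives tert-butyl 5-(ArO)-8-chloro-7-methyl-2-phenyl-4H-1,3,2-benzodioxaborine-6-carboxylate F10. Exchange with propane-1,3-diol releases tert-butyl 6-(ArO)-3-chloro-4-hydroxy-5-(hydroxymethyl)-2-methylbenzoate F11, and MnO2 in CH2Cl2 oxidizes the benzylic alcohol to 14.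

## Further compounds

F1 | step 6 | 4-bromo-2-fluoro-6-methylbenzaldehyde | Cc1cc(Br)cc(F)c1C=O
F2 | step 6 | 2-(ArO)-4-bromo-6-methylbenzaldehyde | Cc1cc(Br)cc(Oc2c(C)c(C(=O)OC)c(OCc3ccccc3)c(C)c2OCc2ccccc2)c1C=O
F3 | step 6 | 2-(ArO)-4-bromo-6-methylbenzoic acid | Cc1cc(Br)cc(Oc2c(C)c(C(=O)OC)c(OCc3ccccc3)c(C)c2OCc2ccccc2)c1C(=O)O
F4 | step 6 | tert-butyl 2-(ArO)-4-bromo-6-methylbenzoate | Cc1cc(Br)cc(Oc2c(C)c(C(=O)OC)c(OCc3ccccc3)c(C)c2OCc2ccccc2)c1C(=O)OC(C)(C)C
F5 | step 6 | tert-butyl 2-(ArO)-6-methyl-4-(4,4,5,5-tetramethyl-1,3,2-dioxaborolan-2-yl)benzoate | Cc1cc(B2OC(C)(C)C(C)(C)O2)cc(Oc2c(C)c(C(=O)OC)c(OCc3ccccc3)c(C)c2OCc2ccccc2)c1C(=O)OC(C)(C)C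
F6 | step 5 | (2E)-3-chlorobut-2-enoic acid | C/C(Cl)=C\C(=O)O
F7 | step 5 | tert-butyl (2E)-3-chlorobut-2-enoate | C/C(Cl)=C\C(=O)OC(C)(C)C
F8 | step 7 | tert-butyl 2-(ArO)-4-[(tert-butyldimethylsilyl)oxy]-6-methylcyclohexa-1,3-diene-1-carboxylate (racemic) | CC1CC(O[Si](C)(C)C(C)(C)C)=CC(Oc2c(C)c(C(=O)OC)c(OCc3ccccc3)c(C)c2OCc2ccccc2)=C1C(=O)OC(C)(C)C
F9 | step 8 | tert-butyl 6-(ArO)-3-bromo-4-hydroxy-2-methylbenzoate | Cc1c(Br)c(O)cc(Oc2c(C)c(C(=O)OC)c(OCc3ccccc3)c(C)c2OCc2ccccc2)c1C(=O)OC(C)(C)C
F10 | step 9 | tert-butyl 5-(ArO)-8-chloro-7-methyl-2-phenyl-4H-1,3,2-benzodioxaborine-6-carboxylate | Cc1c(Cl)c2OB(c3ccccc3)OCc2c(Oc2c(C)c(C(=O)OC)c(OCc3ccccc3)c(C)c2OCc2ccccc2)c1C(=O)OC(C)(C)C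
F11 | step 9 | tert-butyl 6-(ArO)-3-chloro-4-hydroxy-5-(hydroxymethyl)-2-methylbenzoate | Cc1c(Cl)c(O)c(CO)c(Oc2c(C)c(C(=O)OC)c(OCc3ccccc3)c(C)c2OCc2ccccc2)c1C(=O)OC(C)(C)C
A1 | alternative 1 | depsidone lacking the formyl group, C3' methyl ether, C6' carbonyl closed as lactone onto the C4 oxygen | COC(=O)c1c(C)c2Oc3cc(OC)c(Cl)c(C)c3C(=O)Oc2c(C)c1O
A2 | alternative 1 | methyl 4-(but-2-ynoyloxy)-3-[(3-chloro-4-methoxy-2-oxo-2H-pyran-6-yl)oxy]-6-hydroxy-2,5-dimethylbenzoate | COC(=O)c1c(C)c(Oc2cc(OC)c(Cl)c(=O)o2)c(OC(=O)C#CC)c(C)c1O
A3 | alternative 2 | methyl 3-[2-(tert-butoxycarbonyl)-4-chloro-5-methoxy-3-methylphenoxy]-4-hydroxy-6-methoxy-2,5-dimethylbenzoate | COC(=O)c1c(C)c(Oc2cc(OC)c(Cl)c(C)c2C(=O)OC(C)(C)C)c(O)c(C)c1OC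
A4 | alternative 2 | tert-butyl 6-{[2,2-bis(trimethylsilyloxy)ethenyl]oxy}-3-chloro-4-methoxy-2-methylbenzoate | C[Si](C)(C)OC(O[Si](C)(C)C)=COc1cc(OC)c(Cl)c(C)c1C(=O)OC(C)(C)C
A5 | alternative 2 | methyl 4-methoxy-3,6-dimethyl-2-oxo-2H-pyran-5-carboxylate | COC(=O)c1c(C)oc(=O)c(C)c1OC
A6 | alternative 3 | methyl 3-[2-(tert-butoxycarbonyl)-4-chloro-5-methoxy-3-methylphenoxy]-6-hydroxy-2,5-dimethyl-4-[(triisopropylsilyl)oxy]benzoate | COC(=O)c1c(C)c(Oc2cc(OC)c(Cl)c(C)c2C(=O)OC(C)(C)C)c(O[Si](C(C)C)(C(C)C)C(C)C)c(C)c1O
A7 | alternative 3 | methyl (2E)-4-[2-(tert-butoxycarbonyl)-4-chloro-5-methoxy-3-methylphenoxy]-5-chloro-3-methyl-5-oxopent-2-enoate (racemic) | COC(=O)/C=C(\C)C(Oc1cc(OC)c(Cl)c(C)c1C(=O)OC(C)(C)C)C(Cl)=O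
A8 | alternative 3 | triisopropyl(prop-1-yn-1-yloxy)silane | CC#CO[Si](C(C)C)(C(C)C)C(C)C
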